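**Retrosynthetic overview**

1. The C6–CH3 bond is cut last: methyl transfer to a cyclic peroxycarbenium ion at C6 leads back to a C6 methoxy peroxyketal of the complete bicycle.
2. Both C–O bonds of the peroxide are then cut, C6–OO as the hydroperoxy ketal of a C6 ketone and C3–O as an oxa-Michael addition to the C2=C3 bond of a butenolide. The enabling feature is that the O–O unit bridges C6, which is at the ketone oxidation level once its methyl is removed, and C3, which is β to the lactone carbonyl C1 and three bonds from C6.
3. The keto-butenolide comes from a C4 tertiary alcohol and a C3 aldehyde (ketenylidene ylide), C4 from a copper–bis(oxazoline) pyruvate aldol, and the C6–C7 bond from a Fukuyama ketone synthesis.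
4. The side chain gets C8 by Evans alkylation with a dienyl bromide made by two E-selective Wittig reactions on phenylacetaldehyde.
5. Ring order: γ-lactone (butenolide, step 13) first, 1,2-dioxane (step 14) last.

Key step: step 14

Remark: carbons are numbered along the target's chain, C1 (lactone C=O) to C14 (benzylic CH2); C3 and C6 carry the peroxide, C4 the lactone oxygen, C8 the side-chain methyl stereocenter.

**Route**

Step 1
Reactants: 1 phenylacetaldehyde; 2 2-(triphenylphosphoranylidene)propanal
Product: 3 (2E)-2-methyl-4-phenylbut-2-enal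
Conditions: toluene, 80 °C, slow addition of 1
Reagents that add atoms: none
Why: Wittig olefination with a formyl-stabilized ylide should give the E-trisubstituted enal, because oxaphosphetane formation is reversible for stabilized ylides and the E isomer is the more stable one; no stereocenter is formed.

Step 2
Reactants: 3 (2E)-2-methyl-4-phenylbut-2-enal; 4 ethyl 2-(triphenylphosphoranylidene)propanoate
Product: 5 ethyl (2E,4E)-2,4-dimethyl-6-phenylhexa-2,4-dienoate
Conditions: CH2Cl2, 40 °C
Reagents that add atoms: none
Why: A second Wittig olefination, now with an ester-stabilized ylide, should again be E-selective on the non-enolizable enal and extends the chain to the conjugated (2E,4E)-dienoate.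

Step 3
Reactants: 5 ethyl (2E,4E)-2,4-dimethyl-6-phenylhexa-2,4-dienoate
Product: 6 (2E,4E)-2,4-dimethyl-6-phenylhexa-2,4-dien-1-ol
Conditions: iBu2AlH (2.2 equiv), CH2Cl2, −78 °C
Reagents that add atoms: none
Why: Aluminium hydride reduction of the ester at low temperature should give the allylic alcohol by 1,2-delivery of hydride and leave the diene geometry untouched.

Step 4
Reactants: 6 (2E,4E)-2,4-dimethyl-6-phenylhexa-2,4-dien-1-ol
Product: 7 [(2E,4E)-6-bromo-3,5-dimethylhexa-2,4-dien-1-yl]benzene
Conditions: CBr4, PPh3, CH2Cl2, 0 °C; used crude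
Reagents that add atoms: carbon tetrabromide, BrC(Br)(Br)Br
Why: Appel bromination converts the primary allylic alcohol into the bromide by SN2 displacement of the oxyphosphonium group, and the low temperature should suppress allylic transposition along the diene.

Step 5
Reactants: 7 [(2E,4E)-6-bromo-3,5-dimethylhexa-2,4-dien-1-yl]benzene; 8 (4R)-4-benzyl-3-propanoyl-1,3-oxazolidin-2-one
Product: 10 (4R)-4-benzyl-3-[(2S,4E,6E)-2,4,6-trimethyl-8-phenylocta-4,6-dienoyl]-1,3-oxazolidin-2-one, via sodium enolate 9 (not isolated)
Conditions: 8, NaN(SiMe3)2, THF, −78 °C; then 7, −78 to −40 °C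
Reagents that add atoms: none
Why: Evans asymmetric alkylation: the sodium-chelated Z-enolate is alkylated by the reactive allylic bromide on the face opposite to the benzyl group of the (4R)-auxiliary, which should set the methyl-bearing stereocenter (C8) as S.

Step 6
Reactants: 10 (4R)-4-benzyl-3-[(2S,4E,6E)-2,4,6-trimethyl-8-phenylocta-4,6-dienoyl]-1,3-oxazolidin-2-one
Product: 11 (2S,4E,6E)-2,4,6-trimethyl-8-phenylocta-4,6-dien-1-ol
Conditions: LiBH4, H2O (1 equiv), Et2O, 0 °C
Reagents that add atoms: none
Why: Reductive removal of the auxiliary with LiBH4 attacks the more electrophilic exocyclic imide carbonyl and gives the primary alcohol without enolization, so that C8 keeps its configuration.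

Step 7
Reactants: 11 (2S,4E,6E)-2,4,6-trimethyl-8-phenylocta-4,6-dien-1-ol
Product: 12 [(2E,4E,7S)-8-iodo-3,5,7-trimethylocta-2,4-dien-1-yl]benzene
Conditions: I2, PPh3, imidazole, CH2Cl2, 0 °C to rt
Reagents that add atoms: iodine, II
Why: Appel-type iodination replaces the primary hydroxyl by iodide in an SN2 step that does not involve the neighbouring stereocenter.

Step 8
Reactants: 13 S-ethyl ethanethioate
Product: 15 [1-(ethylsulfanyl)ethenyl]oxy(trimethyl)silane, via lithium enolate 14 (not isolated)
Conditions: LiN(iPr)2, THF, −78 °C; then Me3SiCl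
Reagents that add atoms: chlorotrimethylsilane, C[Si](C)(C)Cl
Why: Kinetic deprotonation of the thioester followed by O-silylation of the lithium enolate gives the silyl ketene thioacetal, the nucleophile of the Mukaiyama aldol reaction.

Step 9
Reactants: 15 [1-(ethylsulfanyl)ethenyl]oxy(trimethyl)silane; 16 methyl 2-oxopropanoate (methyl pyruvate)
Product: 18 methyl (2R)-4-(ethylsulfanyl)-2-hydroxy-2-methyl-4-oxobutanoate, via silyl ether 17 (not isolated)
Conditions: Cu(OTf)2 (10 mol %), (R,R)-2,2'-(propane-2,2-diyl)bis(4-tert-butyl-4,5-dihydro-1,3-oxazole) (11 mol %), THF, −78 °C; then 1 M HCl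
Reagents that add atoms: none
Why: Catalytic enantioselective Mukaiyama aldol addition: methyl pyruvate is bound through both carbonyl oxygens to the square-planar complex of divalent copper and the bis(oxazoline), whose tert-butyl groups shield one face of the ketone, so that the (R,R)-ligand should give the tertiary alcohol (C4) as 2R, the mirror-image catalyst being the one known to give 2S.

Step 10
Reactants: 12 [(2E,4E,7S)-8-iodo-3,5,7-trimethylocta-2,4-dien-1-yl]benzene; 18 methyl (2R)-4-(ethylsulfanyl)-2-hydroxy-2-methyl-4-oxobutanoate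
Product: 20 methyl (2R,6S,8E,10E)-2-hydroxy-2,6,8,10-tetramethyl-4-oxo-12-phenyldodeca-8,10-dienoate, via alkylzinc iodide 19 (not isolated)
Conditions: 12, Zn, LiCl, THF, 40 °C; then 18 (1.3 equiv), PdCl2(PPh3)2 (5 mol %), toluene, rt
Reagents that add atoms: none
Why: Fukuyama ketone synthesis: zinc inserts into the C–I bond, zerovalent palladium formed in situ inserts into the C–S bond of the thioester, and transmetalation followed by reductive elimination forms the C6–C7 bond under neutral conditions that should tolerate the tertiary hydroxyl, the ester and the diene and touch no stereocenter.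

Step 11
Reactants: 20 methyl (2R,6S,8E,10E)-2-hydroxy-2,6,8,10-tetramethyl-4-oxo-12-phenyldodeca-8,10-dienoate
Product: 21 (2R,6S,8E,10E)-2,6,8,10-tetramethyl-12-phenyldodeca-8,10-diene-1,2,4-triol (both C4 epimers)
Conditions: LiAlH4, THF, 0 °C
Reagents that add atoms: none
Why: Hydride reduction of both the ester and the ketone brings C3 to the alcohol level in one operation; the new carbinol center is formed as both epimers, which does not matter because it is reoxidized in the next step.

Step 12
Reactants: 21 (2R,6S,8E,10E)-2,6,8,10-tetramethyl-12-phenyldodeca-8,10-diene-1,2,4-triol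
Product: 22 (2R,6S,8E,10E)-2-hydroxy-2,6,8,10-tetramethyl-4-oxo-12-phenyldodeca-8,10-dienal
Conditions: (COCl)2, DMSO, CH2Cl2, −78 °C; Et3N, −78 to 0 °C; used crude
Reagents that add atoms: none
Why: Swern oxidation converts the primary alcohol into the aldehyde and the secondary alcohol back into the ketone while the tertiary alcohol cannot react, and the cold non-aqueous conditions should spare the sensitive α-hydroxy aldehyde.

Step 13
Reactants: 22 (2R,6S,8E,10E)-2-hydroxy-2,6,8,10-tetramethyl-4-oxo-12-phenyldodeca-8,10-dienal; 23 (triphenylphosphoranylidene)ethenone (ketenylidene ylide)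
Product: 25 (5R)-5-methyl-5-[(4S,6E,8E)-4,6,8-trimethyl-2-oxo-10-phenyldeca-6,8-dien-1-yl]furan-2(5H)-one, via acyl ylide 24 (not isolated)
Conditions: toluene, 80 °C
Reagents that add atoms: none
Why: Lactonization with the ketenylidene ylide (Bestmann protocol): the tertiary hydroxyl adds to the cumulene to give an ester-stabilized ylide, which closes the five-membered butenolide by intramolecular Wittig reaction with the adjacent aldehyde faster than it could reach the remote ketone.

Step 14
Reactants: 25 (5R)-5-methyl-5-[(4S,6E,8E)-4,6,8-trimethyl-2-oxo-10-phenyldeca-6,8-dien-1-yl]furan-2(5H)-one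
Product: 27 (4aR,7aR)-3-methoxy-4a-methyl-3-[(2S,4E,6E)-2,4,6-trimethyl-8-phenylocta-4,6-dien-1-yl]tetrahydrofuro[3,2-c][1,2]dioxin-6(3H)-one (both C6 anomers), via hydroperoxy ketal 26 (not isolated)
Conditions: H2O2·urea, Sc(OTf)3 (10 mol %), MeOH, 0 °C to rt; evaporation; Et2NH (0.3 equiv), CF3CH2OH, rt
Reagents that add atoms: hydrogen peroxide (as its urea adduct), OO; methanol, CO
Why: Sc(OTf)3 activates the C6 ketone toward addition of methanol and hydrogen peroxide, which gives the α-methoxy hydroperoxide 26, and diethylamine then deprotonates the hydroperoxide so that its terminal oxygen adds to C3 of the butenolide and the lactone enolate is protonated at C2. The closest known reaction type is the hydroperoxyketalization of a ketone followed by base-mediated intramolecular oxa-Michael addition to an enoate, the standard entry to 3-alkoxy-1,2-dioxanes, together with the cyclization of tertiary hydroperoxides onto γ,γ-disubstituted butenolides. The 1,2-dioxane closes in the 6-exo-trig mode, the C2=C3 bond being exocyclic to the ring formed from O, O, C6, C5, C4 and C3. The new C3 stereocenter is controlled by the quaternary C4: the peroxide is tethered through C5 to C4, so it can reach C3 only on the face of the butenolide that bears C5, which forces the cis ring fusion (3R); the new C6 center is not controlled and forms as both anomers, which is without consequence because it is ionized and reset in step 15. The step needs chemoselective O-attack of the hydroperoxide in competition with aza-Michael addition of the amine and with base-induced β-elimination of the C4 carboxylate, and regioselective attack at C3; the first is secured by converting the enolizable β-acyloxy ketone completely into the non-enolizable ketal before any base is added and by the α-effect nucleophilicity of the hydroperoxide in CF3CH2OH, the second by C3 being the only acceptor carbon within reach of a six-membered transition state.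

Step 15
Reactants: 27 (4aR,7aR)-3-methoxy-4a-methyl-3-[(2S,4E,6E)-2,4,6-trimethyl-8-phenylocta-4,6-dien-1-yl]tetrahydrofuro[3,2-c][1,2]dioxin-6(3H)-one
Product: 28 (3R,4aR,7aR)-3,4a-dimethyl-3-[(2S,4E,6E)-2,4,6-trimethyl-8-phenylocta-4,6-dien-1-yl]tetrahydrofuro[3,2-c][1,2]dioxin-6(3H)-one
Conditions: AlMe3 (4 equiv), Me3SiOTf (1.2 equiv), CH2Cl2, −78 to −40 °C; aqueous NaHCO3
Reagents that add atoms: trimethylaluminium, C[Al](C)C
Why: Proposed new method: Me3SiOTf should ionize the anomeric methoxy group of either anomer to the same six-membered cyclic peroxycarbenium ion (the intermediate of the known Lewis-acid substitutions of 3-alkoxy-1,2-dioxanes and 3-alkoxy-1,2-dioxolanes by allylsilanes and silyl ketene acetals), and AlMe3, the reagent that methylates tetrahydropyranyl oxocarbenium ions generated from ketals and that has been used for C-alkylation of lactol derivatives of peroxide-containing trioxanes, should transfer methyl along the axial trajectory of the half-chair that has the C4 acyloxy oxygen pseudoaxial and the C4 methyl pseudoequatorial, that is, cis to the lactone oxygen and anti to the C4 methyl, which sets C6 as R.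

**Compound list**

1 | phenylacetaldehyde | O=CCc1ccccc1 | starting material
2 | 2-(triphenylphosphoranylidene)propanal | CC(C=O)=P(c1ccccc1)(c1ccccc1)c1ccccc1 | starting material
3 | (2E)-2-methyl-4-phenylbut-2-enal | O=C/C(C)=C/Cc1ccccc1 | intermediate
4 | ethyl 2-(triphenylphosphoranylidene)propanoate | CCOC(=O)C(C)=P(c1ccccc1)(c1ccccc1)c1ccccc1 | starting material
5 | ethyl (2E,4E)-2,4-dimethyl-6-phenylhexa-2,4-dienoate | CCOC(=O)/C(C)=C/C(C)=C/Cc1ccccc1 | intermediate
6 | (2E,4E)-2,4-dimethyl-6-phenylhexa-2,4-dien-1-ol | OC/C(C)=C/C(C)=C/Cc1ccccc1 | intermediate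
7 | [(2E,4E)-6-bromo-3,5-dimethylhexa-2,4-dien-1-yl]benzene | BrC/C(C)=C/C(C)=C/Cc1ccccc1 | intermediate
8 | (4R)-4-benzyl-3-propanoyl-1,3-oxazolidin-2-one | CCC(=O)N1C(=O)OC[C@H]1Cc1ccccc1 | starting material
9 | sodium (Z)-enolate of 8 | C/C=C(\[O-])N1C(=O)OC[C@H]1Cc1ccccc1.[Na+] | intermediate
10 | (4R)-4-benzyl-3-[(2S,4E,6E)-2,4,6-trimethyl-8-phenylocta-4,6-dienoyl]-1,3-oxazolidin-2-one | c1ccccc1C/C=C(C)/C=C(C)/C[C@H](C)C(=O)N1C(=O)OC[C@H]1Cc1ccccc1 | intermediate
11 | (2S,4E,6E)-2,4,6-trimethyl-8-phenylocta-4,6-dien-1-ol | c1ccccc1C/C=C(C)/C=C(C)/C[C@H](C)CO | intermediate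
12 | [(2E,4E,7S)-8-iodo-3,5,7-trimethylocta-2,4-dien-1-yl]benzene | c1ccccc1C/C=C(C)/C=C(C)/C[C@H](C)CI | intermediate
13 | S-ethyl ethanethioate | CC(=O)SCC | starting material
14 | lithium enolate of 13 | [Li+].[O-]C(=C)SCC | intermediate
15 | [1-(ethylsulfanyl)ethenyl]oxy(trimethyl)silane | C=C(O[Si](C)(C)C)SCC | intermediate
16 | methyl 2-oxopropanoate (methyl pyruvate) | CC(=O)C(=O)OC | starting material
17 | methyl (2R)-4-(ethylsulfanyl)-2-methyl-4-oxo-2-[(trimethylsilyl)oxy]butanoate | CCSC(=O)C[C@@](C)(O[Si](C)(C)C)C(=O)OC | intermediate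
18 | methyl (2R)-4-(ethylsulfanyl)-2-hydroxy-2-methyl-4-oxobutanoate | CCSC(=O)C[C@@](C)(O)C(=O)OC | intermediate
19 | iodido[(2S,4E,6E)-2,4,6-trimethyl-8-phenylocta-4,6-dien-1-yl]zinc | c1ccccc1C/C=C(C)/C=C(C)/C[C@H](C)C[Zn]I | intermediate
20 | methyl (2R,6S,8E,10E)-2-hydroxy-2,6,8,10-tetramethyl-4-oxo-12-phenyldodeca-8,10-dienoate | c1ccccc1C/C=C(C)/C=C(C)/C[C@H](C)CC(=O)C[C@@](C)(O)C(=O)OC | intermediate
21 | (2R,6S,8E,10E)-2,6,8,10-tetramethyl-12-phenyldodeca-8,10-diene-1,2,4-triol (both C4 epimers) | c1ccccc1C/C=C(C)/C=C(C)/C[C@H](C)CC(O)C[C@@](C)(O)CO | intermediate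
22 | (2R,6S,8E,10E)-2-hydroxy-2,6,8,10-tetramethyl-4-oxo-12-phenyldodeca-8,10-dienal | c1ccccc1C/C=C(C)/C=C(C)/C[C@H](C)CC(=O)C[C@@](C)(O)C=O | intermediate
23 | (triphenylphosphoranylidene)ethenone | O=C=C=P(c1ccccc1)(c1ccccc1)c1ccccc1 | starting material
24 | (triphenylphosphoranylidene)acetate of the tertiary hydroxyl of 22 (acyl ylide) | c1ccccc1C/C=C(C)/C=C(C)/C[C@H](C)CC(=O)C[C@@](C)(OC(=O)C=P(c2ccccc2)(c2ccccc2)c2ccccc2)C=O | intermediate
25 | (5R)-5-methyl-5-[(4S,6E,8E)-4,6,8-trimethyl-2-oxo-10-phenyldeca-6,8-dien-1-yl]furan-2(5H)-one | c1ccccc1C/C=C(C)/C=C(C)/C[C@H](C)CC(=O)C[C@@]1(C)OC(=O)C=C1 | intermediate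
26 | (5R)-5-[(4S,6E,8E)-2-hydroperoxy-2-methoxy-4,6,8-trimethyl-10-phenyldeca-6,8-dien-1-yl]-5-methylfuran-2(5H)-one (both epimers at the ketal carbon) | c1ccccc1C/C=C(C)/C=C(C)/C[C@H](C)CC(OC)(OO)C[C@@]1(C)OC(=O)C=C1 | intermediate
27 | (4aR,7aR)-3-methoxy-4a-methyl-3-[(2S,4E,6E)-2,4,6-trimethyl-8-phenylocta-4,6-dien-1-yl]tetrahydrofuro[3,2-c][1,2]dioxin-6(3H)-one (cis-fused; both C6 anomers) | c1ccccc1C/C=C(C)/C=C(C)/C[C@H](C)CC1(OC)C[C@@]2(C)OC(=O)C[C@H]2OO1 | intermediate
28 | (3R,4aR,7aR)-3,4a-dimethyl-3-[(2S,4E,6E)-2,4,6-trimethyl-8-phenylocta-4,6-dien-1-yl]tetrahydrofuro[3,2-c][1,2]dioxin-6(3H)-one | CC(=C\Cc1ccccc1)/C=C(\C)C[C@H](C)C[C@]1(C)C[C@@]2(C)OC(=O)C[C@H]2OO1 | target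

**Step count and risks**

Total step count: 15. Longest linear sequence: 13 steps (steps 1 to 7, then 10 to 15).

Steps most likely to fail:

1. Step 15 (proposed new method). The methyl transfer may show poor facial selectivity, the peroxycarbenium ion may fragment or lose a proton to a cyclic peroxy enol ether, or the organoaluminium may reduce the O–O bond. The fallback uses known chemistry, sets out from 25 and returns to the route at 28, at the price of giving up the control of C6. Methylenation of the ketone of 25 with Zn, CH2Br2 and TiCl4 would give the exocyclic alkene F1. Cobalt-catalysed hydroperoxysilylation (Isayama–Mukaiyama conditions: Co(C11H19O2)2, the bis(2,2,6,6-tetramethylheptane-3,5-dionate) of divalent cobalt, O2, Et3SiH, ClCH2CH2Cl) would add hydrogen and the silylperoxy group across the alkene in the Markovnikov sense to give the triethylsilyl peroxide F2 as both C6 epimers. Desilylation with HCl in MeOH would give the tertiary hydroperoxide F3, and cyclization with Et2NH in CF3CH2OH would give 28 together with the C6 epimer of the target F4, to be separated by preparative HPLC. The conjugated diene may compete for the cobalt hydride.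

2. Step 14 (key step). Ketalization may be incomplete, so that base opens the butenolide by β-elimination of the C4 carboxylate, the hydroperoxy ketal may revert to the ketone, or the amine may add to the butenolide. The fallback sets out from 25 and returns at 27, replacing the mixed ketal by a symmetrical peroxide donor. Re2O7-catalysed reaction of 25 with 50% aqueous H2O2 in CH3CN would give the geminal dihydroperoxide F5. Cyclization of one hydroperoxy group onto C3 with Et2NH in CF3CH2OH would give the anomeric hydroperoxide F6, and acid-catalysed exchange of the remaining anomeric hydroperoxy group in MeOH with camphorsulfonic acid would give 27.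

3. Step 13. The β-hydroxy ketone may undergo retro-aldol fragmentation or dehydration under the basic ylide at 80 °C, and acylation of the hindered tertiary hydroxyl may be slow. The fallback sets out from 20 and returns at 25; it masks the ketone so that no β-hydroxy ketone meets base and replaces the reduction–oxidation pair by a partial reduction. Ketalization of 20 with Me3SiOCH2CH2OSiMe3 and catalytic Me3SiOTf in CH2Cl2 at −78 °C would give the dioxolane ketal F7. Reduction with iBu2AlH at −78 °C would give the α-hydroxy aldehyde F8, lactonization with ylide 23 in toluene at 80 °C would give the ketal-protected butenolide F9, and hydrolysis with pyridinium p-toluenesulfonate in aqueous acetone would give 25.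

Further compounds
F1 | step 15 | exocyclic-methylene analogue of 25 (C6=CH2 in place of C6=O) | c1ccccc1C/C=C(C)/C=C(C)/C[C@H](C)CC(=C)C[C@@]1(C)OC(=O)C=C1
F2 | step 15 | triethylsilyl peroxide at C6 of the methyl-bearing butenolide (both C6 epimers) | c1ccccc1C/C=C(C)/C=C(C)/C[C@H](C)CC(C)(OO[Si](CC)(CC)CC)C[C@@]1(C)OC(=O)C=C1
F3 | step 15 | tertiary C6 hydroperoxide of the butenolide (both C6 epimers) | c1ccccc1C/C=C(C)/C=C(C)/C[C@H](C)CC(C)(OO)C[C@@]1(C)OC(=O)C=C1
F4 | step 15 | C6 epimer of 28 | CC(=C\Cc1ccccc1)/C=C(\C)C[C@H](C)C[C@@]1(C)C[C@@]2(C)OC(=O)C[C@H]2OO1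
F5 | step 14 | geminal C6 dihydroperoxide derived from 25 | c1ccccc1C/C=C(C)/C=C(C)/C[C@H](C)CC(OO)(OO)C[C@@]1(C)OC(=O)C=C1
F6 | step 14 | C6 hydroperoxy analogue of 27 (both anomers) | c1ccccc1C/C=C(C)/C=C(C)/C[C@H](C)CC1(OO)C[C@@]2(C)OC(=O)C[C@H]2OO1
F7 | step 13 | ethylene ketal of 20 | c1ccccc1C/C=C(C)/C=C(C)/C[C@H](C)CC1(OCCO1)C[C@@](C)(O)C(=O)OC
F8 | step 13 | ethylene ketal of 22 | c1ccccc1C/C=C(C)/C=C(C)/C[C@H](C)CC1(OCCO1)C[C@@](C)(O)C=O
F9 | step 13 | ethylene ketal of 25 | c1ccccc1C/C=C(C)/C=C(C)/C[C@H](C)CC1(OCCO1)C[C@@]2(C)OC(=O)C=C2
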